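If the L charged is what stops solid Q from falling, the number to reckon is what each Q lost from the solid costs in L.

in all of them: Q 0.059 M

| run | L | remark | time |
|---|---|---|---|
| ash | 0.032 M | run made earlier |  |
| birch | 0.071 M | run made earlier |  |
| flask | 0.0472 M |  | 3.0 d |

- ash (time / d: Q / %, J / %): 0.625: 71.0, 2.1; 1.25: 64.6, 0.1; 1.67: 62.8, 1.1; 2.50: 63.4, 2.3
- birch (time / d: Q / %, J / %): 0.333: 75.3, 0; 0.833: 45.3, 1.6; 1.67: 30.8, 2.8; 2.50: 30.0, 2.3

(each reading ± 1 percentage point)

- as a solid, counted per litre of solution: Q
- at the start none of Q is in solution
- a reading or a percentage of J counts all its forms, free or not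

* amount of Q at 3.0 d, in percent of the Q charged (only what is still solid)
* amount of J at 3.0 d, in percent of the Q charged
* amount of D at 3.0 d, in percent of the Q charged
* amount of X at 3.0 d, in percent of the Q charged

At the start none of Q is in solution, so L has to wait for Q to dissolve. In the birch run the solid is already down to 75.3% at 0.333 d, while J reads 0%. In the middle of the birch run, Q reaches 45.3% at 0.833 d and J reads 1.6%, so J stands at 2.93% of what the readings show as lost from the solid. At the end the solid goes flat: from 62.8% to 63.4% in the ash run, and from 30.8% to 30.0% in the birch run, both within a scatter of 1 percentage point.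

At the last readings, the L charged per Q lost is 1.48 in the ash run and 1.72 in the birch run, so the birch run pays more. On a logarithmic scale the flask's L charge stands half of the way from ash to birch, so the geometric mean is taken: 1.60. This is the price P, moles of L spent per mole of Q leaving the solid, with the L charged counted as spent. Taking the flask as flat by 3.0 d, this reckoning leaves 49.9% of Q solid.

The forecast, interpolating in its own way, gives Q 49.5%, J 2%, D 19% and X 29.5%, on the ground that “L appears to be spent”.

The flask gives Q 50.9%, J 1.99%, D 2.94% and X 37.5%.

    E + L → J (k = 18.7 M⁻¹ h⁻¹)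
    E + L → D (k = 9.93 M⁻¹ h⁻¹)
    L + J → X (k = 57.8 M⁻¹ h⁻¹)
    L + D → X (k = 16.0 M⁻¹ h⁻¹)
    E + J ⇌ G, settled at all times (K = 29.0 M⁻¹)
    Q ⇌ E, rate k6*(cs6 - [E]) while solid is left; crystals form when [E] > cs6 (solubility = 3.80 mM, k = 0.714 h⁻¹)

In the flask L is the limiting reagent, with 0% left, and P comes out at 1.63. The forecast parts from the flask at D and X, while the flask also holds 6.44% as dissolved E. The neighbouring flask charges 0.12 M of L on the same Q. Clearing the solid at the carried price takes 0.0942 M, less than that charge, so the reckoning leaves no solid, and that flask shows Q 0%. With 2.02% of its L left, its P is 1.99, and its X stands at 99.4%.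

Readings and results come from a simulation for an exercise.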